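## Retrosynthetic overview

1. Ajugaciliatin A ⇐ HOCl across the 4(18)-alkene of diester 31 ⇐ double acylation of diol 29 ⇐ Nozaki–Hiyama–Kishi union of aldehyde 27 with ready-made 4-bromobutenolide (butenolide ring brought in intact, last).
2. All ring oxygens hang on an 18-nor-4-ketone: O6 by oxime-directed C–H acetoxylation, O19 by hydroxyl-directed C–H silylation/oxidation, O1 by dienol ether/singlet-oxygen γ-oxygenation; C18 returns by methylenation.
3. The 4-ketone ⇐ exocyclic enone 7 (ozonolysis, enol triflation, hydrogenolysis).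
4. Decalin 7 ⇐ acyclic (2R,3R)-epoxy-triene 5 in one cationic cascade: ring A (C4–C5), then ring B (C9–C10), then H9→C8, Me C10→C9, H5→C10, Me C4→C5, H3→C4 (ketone).
5. 5 ⇐ (3E,7E)-homofarnesol (chlorination, SeO2 oxidation, Sharpless epoxidation/silylation).

Assumption: (3E,7E)-homofarnesol is bought (industrial Ambrox intermediate); names use neo-clerodane numbering and its parent configuration (8α-Me, 9α-Me, 10β-H, C19 on C5 α, C11 on C9 β).

## Route

Step 1
Reactants: 1 (3E,7E)-homofarnesol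
Product: 2 (3E,7E)-1-chloro-4,8,12-trimethyltrideca-3,7,11-triene
Conditions: NCS, PPh3, CH2Cl2, 0 °C → rt
Reagents that add atoms: N-chlorosuccinimide, ClN1C(=O)CCC1=O
Why: Appel-type chlorination (SN2 on the alkoxyphosphonium) of the primary homoallylic alcohol leaves the trisubstituted alkenes alone and gives a C12 stub that is neither nucleophilic nor cation-destabilising in the later cascade.

Step 2
Reactants: 2 (3E,7E)-1-chloro-4,8,12-trimethyltrideca-3,7,11-triene
Product: 3 (2E,6E,10E)-13-chloro-2,6,10-trimethyltrideca-2,6,10-trien-1-ol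
Conditions: SeO2 (10 mol%), t-BuOOH, salicylic acid (cat.), CH2Cl2, rt
Reagents that add atoms: tert-butyl hydroperoxide, CC(C)(C)OO
Why: Catalytic SeO2 allylic oxidation (ene reaction then [2,3]-shift) attacks the E-methyl of the terminal, most accessible trisubstituted alkene, so the oxidised methyl is the one that later stays on C4 (C18) and the Z-methyl is the one that migrates (C19).

Step 3
Reactants: 3 (2E,6E,10E)-13-chloro-2,6,10-trimethyltrideca-2,6,10-trien-1-ol
Product: 5 tert-butyl{[(2R,3R)-3-[(3E,7E)-10-chloro-3,7-dimethyldeca-3,7-dien-1-yl]-2-methyloxiran-2-yl]methoxy}diphenylsilane, via epoxy alcohol 4 (not isolated)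
Conditions: Ti(OiPr)4 (10 mol%), D-(−)-DET (12 mol%), t-BuOOH, 4 Å MS, CH2Cl2, −20 °C; then Me2S; TBDPSCl, imidazole, DMAP (cat.), 0 °C → rt
Reagents that add atoms: tert-butyl hydroperoxide, CC(C)(C)OO; tert-butyldiphenylsilyl chloride, CC(C)(C)[Si](Cl)(c1ccccc1)c1ccccc1
Why: Sharpless asymmetric epoxidation touches only the allylic-alcohol alkene and D-(−)-tartrate gives the (2R,3R)-epoxy alcohol (L-(+)-tartrate gives 2S,3S with E-allylic alcohols), which is silylated in situ so that no free alkoxide can interfere with the cationic step.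

Step 4
Reactants: 5 tert-butyl{[(2R,3R)-3-[(3E,7E)-10-chloro-3,7-dimethyldeca-3,7-dien-1-yl]-2-methyloxiran-2-yl]methoxy}diphenylsilane
Product: 7 12-chloro-13,14,15,16-tetranor-neo-clerod-4(18)-en-3-one, via β-silyloxy ketone 6 (not isolated)
Conditions: MeAlCl2 (3 equiv), CH2Cl2 (5 mM), −90 → −30 °C; then DBU, −30 °C → rt
Reagents that add atoms: none
Why: Proposed new method: MeAlCl2 opens the epoxide at its tertiary carbon with anti attack by the 5(10)-alkene through a chair–chair fold (the epoxide configuration fixes the absolute sense and puts the Z-methyl axial), ring B closes to the C8 cation of an ent-labdane zwitterion, and in the non-basic medium the charge is drawn back to the aluminate by five antiperiplanar axial 1,2-shifts (H9→C8, Me C10→C9, H5→C10, Me C4→C5, H3→C4) that set C8, C9, C10 and C5 and end irreversibly as C3 ketone 6, which loses silanol (E1cB) with DBU; the closest known chemistry is Lewis-acid epoxy-polyene bicyclisation, the Lewis-acid-induced collapse of cation–olefin zwitterions to ketones by successive 1,2-hydride/alkyl shifts, and the friedelin-type backbone rearrangement.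

Step 5
Reactants: 7 12-chloro-13,14,15,16-tetranor-neo-clerod-4(18)-en-3-one
Product: 8 12-chloro-13,14,15,16,18-pentanor-neo-clerodane-3,4-dione
Conditions: O3, CH2Cl2, −78 °C; then Me2S
Reagents that add atoms: ozone, [O-][O+]=O
Why: Ozonolysis cleaves the only C=C (the exocyclic enone methylene) to the 1,2-dione, which sits as the Δ2-enol (diosphenol) because C5 is quaternary.

Step 6
Reactants: 8 12-chloro-13,14,15,16,18-pentanor-neo-clerodane-3,4-dione
Product: 9 12-chloro-4-oxo-13,14,15,16,18-pentanor-neo-clerod-2-en-3-yl trifluoromethanesulfonate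
Conditions: Tf2O, 2,6-lutidine, CH2Cl2, −78 → 0 °C
Reagents that add atoms: triflic anhydride, O=S(=O)(OS(=O)(=O)C(F)(F)F)C(F)(F)F
Why: O-Triflation of the diosphenol is regiospecific because only C2 can enolise, so the C3 oxygen is singled out for removal.

Step 7
Reactants: 9 12-chloro-4-oxo-13,14,15,16,18-pentanor-neo-clerod-2-en-3-yl trifluoromethanesulfonate
Product: 11 12-chloro-13,14,15,16,18-pentanor-neo-clerodan-4-one, via enone 10 (not isolated)
Conditions: H2 (1 atm), 10% Pd/C, Et3N, EtOAc, rt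
Reagents that add atoms: none
Why: Pd-catalysed hydrogenolysis of the vinyl C–OTf bond gives enone 10, whose disubstituted alkene is hydrogenated in the same flask, while the primary chloride and the hindered ketone are inert and no stereocentre is formed.

Step 8
Reactants: 11 12-chloro-13,14,15,16,18-pentanor-neo-clerodan-4-one
Product: 12 12-chloro-13,14,15,16,18-pentanor-neo-clerodan-4-one (E)-O-methyl oxime
Conditions: MeONH2·HCl, pyridine, EtOH, 70 °C
Reagents that add atoms: O-methylhydroxylamine hydrochloride, CON.Cl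
Why: Oxime-ether condensation places OMe anti to the quaternary C5 (E), so the nitrogen lone pair points toward C5/C6 for the directed C–H step.

Step 9
Reactants: 12 12-chloro-13,14,15,16,18-pentanor-neo-clerodan-4-one (E)-O-methyl oxime
Product: 14 12-chloro-6α-hydroxy-13,14,15,16,18-pentanor-neo-clerodan-4-one (E)-O-methyl oxime, via 6α-acetate 13 (not isolated)
Conditions: Pd(OAc)2 (10 mol%), PhI(OAc)2, AcOH/Ac2O, 100 °C; evaporate; K2CO3, MeOH, 40 °C
Reagents that add atoms: (diacetoxyiodo)benzene, CC(=O)OI(OC(C)=O)c1ccccc1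
Why: Oxime-directed Pd(II)/Pd(IV) C(sp3)–H acetoxylation needs a β-C–H coplanar with C=N, and only the equatorial (peri) H6α qualifies (the C19 methyl is axial and orthogonal), so a five-membered palladacycle forms at C6 and C–O reductive elimination with retention gives the equatorial 6α-acetate, which is methanolysed in the same flask.

Step 10
Reactants: 14 12-chloro-6α-hydroxy-13,14,15,16,18-pentanor-neo-clerodan-4-one (E)-O-methyl oxime
Product: 17 12-chloro-6α,19-dihydroxy-13,14,15,16,18-pentanor-neo-clerodan-4-one (E)-O-methyl oxime, via hydridosilyl ether 15 (not isolated), via oxasilolane 16 (not isolated)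
Conditions: Et2SiH2, [Ir(cod)OMe]2 (0.5 mol%), THF, rt; then [Ir(cod)OMe]2 (1 mol%), Me4phen, norbornene, THF, 100 °C; then H2O2, KHCO3, THF/MeOH, 50 °C
Reagents that add atoms: hydrogen peroxide, OO
Why: Hydroxyl-directed Ir-catalysed γ-C–H silylation is selective for primary C–H, C19 is the only methyl γ to O6 and is gauche to the equatorial oxygen, and Tamao–Fleming oxidation of the oxasilolane gives the 1,3-diol without touching any stereocentre.

Step 11
Reactants: 17 12-chloro-6α,19-dihydroxy-13,14,15,16,18-pentanor-neo-clerodan-4-one (E)-O-methyl oxime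
Product: 18 6α,19-diacetoxy-12-chloro-13,14,15,16,18-pentanor-neo-clerodan-4-one (E)-O-methyl oxime
Conditions: Ac2O, DMAP, pyridine, rt → 40 °C
Reagents that add atoms: acetic anhydride, CC(=O)OC(C)=O
Why: DMAP-catalysed acetylation installs both target acetates at once on the primary and the hindered equatorial secondary alcohol.

Step 12
Reactants: 18 6α,19-diacetoxy-12-chloro-13,14,15,16,18-pentanor-neo-clerodan-4-one (E)-O-methyl oxime
Product: 19 6α,19-diacetoxy-12-chloro-13,14,15,16,18-pentanor-neo-clerodan-4-one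
Conditions: glyoxylic acid (50% aq.), AcOH, THF, 45 °C
Reagents that add atoms: water, O
Why: Acid-catalysed transoximation to the more electrophilic glyoxylic acid frees the hindered ketone under conditions that keep the acetates, and the β-acyloxy ketone cannot eliminate because C5 has no hydrogen.

Step 13
Reactants: 19 6α,19-diacetoxy-12-chloro-13,14,15,16,18-pentanor-neo-clerodan-4-one
Product: 20 6α,19-diacetoxy-12-chloro-13,14,15,16,18-pentanor-neo-clerod-2-en-4-one
Conditions: IBX, DMSO/PhF, 75 °C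
Reagents that add atoms: none
Why: IBX dehydrogenation via the enol can only give the Δ2-enone because C3 is the sole enolisable α-carbon.

Step 14
Reactants: 20 6α,19-diacetoxy-12-chloro-13,14,15,16,18-pentanor-neo-clerod-2-en-4-one
Product: 23 6α,19-diacetoxy-12-chloro-1β-hydroxy-13,14,15,16,18-pentanor-neo-clerod-2-en-4-one, via silyl dienol ether 21 (not isolated), via 1,4-endoperoxide 22 (not isolated)
Conditions: TMSOTf, Et3N, CH2Cl2, 0 °C; then O2, TPP, hν, −78 °C; then PPh3, −78 °C → rt; aq. citric acid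
Reagents that add atoms: dioxygen, O=O
Why: With no α′-hydrogen, γ-deprotonation gives the 2-silyloxy-1,3-diene, which adds singlet oxygen in a [4+2] cycloaddition on the β face, anti to the axial C19 substituent on C5, so that O–O reduction and collapse of the silyl ketal leave the 1β-hydroxy enone (vinylogous Rubottom-type γ-oxygenation).

Step 15
Reactants: 23 6α,19-diacetoxy-12-chloro-1β-hydroxy-13,14,15,16,18-pentanor-neo-clerod-2-en-4-one
Product: 24 6α,19-diacetoxy-12-chloro-1β-hydroxy-13,14,15,16,18-pentanor-neo-clerodan-4-one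
Conditions: H2 (1 atm), RhCl(PPh3)3 (10 mol%), benzene/EtOH, rt
Reagents that add atoms: none
Why: Homogeneous (Wilkinson) hydrogenation saturates the cis-disubstituted enone alkene without hydrogenolysis of the allylic C1–O bond and creates no stereocentre.

Step 16
Reactants: 24 6α,19-diacetoxy-12-chloro-1β-hydroxy-13,14,15,16,18-pentanor-neo-clerodan-4-one
Product: 25 6α,19-diacetoxy-12-chloro-13,14,15,16-tetranor-neo-clerod-4(18)-en-1β-ol
Conditions: Zn, CH2Br2, TiCl4, THF/CH2Cl2, 0 °C → rt
Reagents that add atoms: dibromomethane, BrCBr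
Why: Takai–Lombardo methylenation is non-basic, selective for ketones over acetates and effective on hindered enolisable ketones, and returns C18 as the exocyclic methylene.

Step 17
Reactants: 25 6α,19-diacetoxy-12-chloro-13,14,15,16-tetranor-neo-clerod-4(18)-en-1β-ol
Product: 27 6α,19-diacetoxy-1β-hydroxy-13,14,15,16-tetranor-neo-clerod-4(18)-en-12-al, via iodide 26 (not isolated)
Conditions: NaI (20 mol%), NaHCO3, DMSO, 110 °C
Reagents that add atoms: dimethyl sulfoxide, CS(C)=O
Why: Kornblum oxidation, in which catalytic iodide turns the unhindered primary chloride into iodide 26, DMSO displaces it and bicarbonate collapses the alkoxysulfonium to the aldehyde, leaving acetates, alkene and the secondary alcohol untouched.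

Step 18
Reactants: 27 6α,19-diacetoxy-1β-hydroxy-13,14,15,16-tetranor-neo-clerod-4(18)-en-12-al; 28 4-bromofuran-2(5H)-one
Product: 29 (12S)-6α,19-diacetoxy-1β,12-dihydroxy-neo-cleroda-4(18),13-dien-15,16-olide
Conditions: CrCl2 (4 equiv), NiCl2 (2 mol%), chiral sulfonamide–oxazoline ligand (enantiomer directing Re-face attack), Et3N, THF/MeCN, rt
Reagents that add atoms: none
Why: Nozaki–Hiyama–Kishi coupling, in which Ni inserts into the β-bromobutenolide C–Br bond and the derived alkenylchromium(III) adds only to the aldehyde, with the chiral ligand directing Re-face attack to set 12S under reagent control (the ring stereocentres are remote).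

Step 19
Reactants: 29 (12S)-6α,19-diacetoxy-1β,12-dihydroxy-neo-cleroda-4(18),13-dien-15,16-olide; 30 (S)-2-methylbutanoic anhydride
Product: 31 (12S)-6α,19-diacetoxy-1β,12-bis[(2S)-2-methylbutanoyloxy]-neo-cleroda-4(18),13-dien-15,16-olide
Conditions: 30 (3 equiv), DMAP, Et3N, CH2Cl2, rt → 35 °C
Reagents that add atoms: none
Why: DMAP-catalysed acylation with the enantiopure anhydride esterifies both secondary alcohols in one operation without ketene formation, so the acyl α-stereocentres are kept.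

Step 20
Reactants: 31 (12S)-6α,19-diacetoxy-1β,12-bis[(2S)-2-methylbutanoyloxy]-neo-cleroda-4(18),13-dien-15,16-olide
Product: 32 ajugaciliatin A
Conditions: trichloroisocyanuric acid (0.4 equiv), acetone/H2O (4:1), 0 °C
Reagents that add atoms: trichloroisocyanuric acid, ClN1C(=O)N(Cl)C(=O)N(Cl)C1=O; water, O
Why: Chlorohydrin formation, in which electrophilic chlorine adds to the exocyclic methylene from the open β (axial) face and water opens the chloronium ion at tertiary C4 from the α face (anti, Markovnikov) to give 4α-OH/18-Cl, while the electron-poor butenolide alkene does not react.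

## Compound list

1 | (3E,7E)-homofarnesol, (3E,7E)-4,8,12-trimethyltrideca-3,7,11-trien-1-ol | OCC/C=C(\C)CC/C=C(\C)CCC=C(C)C | starting material
2 | (3E,7E)-1-chloro-4,8,12-trimethyltrideca-3,7,11-triene | ClCC/C=C(\C)CC/C=C(\C)CCC=C(C)C | intermediate
3 | (2E,6E,10E)-13-chloro-2,6,10-trimethyltrideca-2,6,10-trien-1-ol | ClCC/C=C(\C)CC/C=C(\C)CC/C=C(\C)CO | intermediate
4 | [(2R,3R)-3-[(3E,7E)-10-chloro-3,7-dimethyldeca-3,7-dien-1-yl]-2-methyloxiran-2-yl]methanol (not isolated) | ClCC/C=C(\C)CC/C=C(\C)CC[C@H]1O[C@]1(C)CO | intermediate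
5 | tert-butyl{[(2R,3R)-3-[(3E,7E)-10-chloro-3,7-dimethyldeca-3,7-dien-1-yl]-2-methyloxiran-2-yl]methoxy}diphenylsilane | ClCC/C=C(\C)CC/C=C(\C)CC[C@H]1O[C@]1(C)CO[Si](c2ccccc2)(c2ccccc2)C(C)(C)C | intermediate
6 | 12-chloro-18-(tert-butyldiphenylsilyloxy)-13,14,15,16-tetranor-neo-clerodan-3-one, 4β-H (not isolated) | ClCC[C@@]1(C)[C@H](C)CC[C@]2(C)[C@@H]1CCC(=O)[C@H]2CO[Si](c3ccccc3)(c3ccccc3)C(C)(C)C | intermediate
7 | 12-chloro-13,14,15,16-tetranor-neo-clerod-4(18)-en-3-one | ClCC[C@@]1(C)[C@H](C)CC[C@]2(C)[C@@H]1CCC(=O)C2=C | intermediate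
8 | 12-chloro-13,14,15,16,18-pentanor-neo-clerodane-3,4-dione (Δ2-enol in solution) | ClCC[C@@]1(C)[C@H](C)CC[C@]2(C)[C@@H]1CCC(=O)C2=O | intermediate
9 | 12-chloro-4-oxo-13,14,15,16,18-pentanor-neo-clerod-2-en-3-yl trifluoromethanesulfonate | ClCC[C@@]1(C)[C@H](C)CC[C@]2(C)[C@@H]1CC=C(OS(=O)(=O)C(F)(F)F)C2=O | intermediate
10 | 12-chloro-13,14,15,16,18-pentanor-neo-clerod-2-en-4-one (not isolated) | ClCC[C@@]1(C)[C@H](C)CC[C@]2(C)[C@@H]1CC=CC2=O | intermediate
11 | 12-chloro-13,14,15,16,18-pentanor-neo-clerodan-4-one | ClCC[C@@]1(C)[C@H](C)CC[C@]2(C)[C@@H]1CCCC2=O | intermediate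
12 | 12-chloro-13,14,15,16,18-pentanor-neo-clerodan-4-one (E)-O-methyl oxime | ClCC[C@@]1(C)[C@H](C)CC[C@]2(C)[C@@H]1CCC/C2=N\OC | intermediate
13 | 6α-acetoxy-12-chloro-13,14,15,16,18-pentanor-neo-clerodan-4-one (E)-O-methyl oxime (not isolated) | ClCC[C@@]1(C)[C@H](C)C[C@H](OC(C)=O)[C@]2(C)[C@@H]1CCC/C2=N\OC | intermediate
14 | 12-chloro-6α-hydroxy-13,14,15,16,18-pentanor-neo-clerodan-4-one (E)-O-methyl oxime | ClCC[C@@]1(C)[C@H](C)C[C@H](O)[C@]2(C)[C@@H]1CCC/C2=N\OC | intermediate
15 | 6α-(diethylsilyloxy) derivative of 14 (not isolated) | ClCC[C@@]1(C)[C@H](C)C[C@H](O[SiH](CC)CC)[C@]2(C)[C@@H]1CCC/C2=N\OC | intermediate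
16 | 6α-O,19-C-diethylsilanediyl oxasilolane of 14 (not isolated) | ClCC[C@@]1(C)[C@H](C)C[C@@H]3O[Si](CC)(CC)C[C@]32[C@@H]1CCC/C2=N\OC | intermediate
17 | 12-chloro-6α,19-dihydroxy-13,14,15,16,18-pentanor-neo-clerodan-4-one (E)-O-methyl oxime | ClCC[C@@]1(C)[C@H](C)C[C@H](O)[C@]2(CO)[C@@H]1CCC/C2=N\OC | intermediate
18 | 6α,19-diacetoxy-12-chloro-13,14,15,16,18-pentanor-neo-clerodan-4-one (E)-O-methyl oxime | ClCC[C@@]1(C)[C@H](C)C[C@H](OC(C)=O)[C@]2(COC(C)=O)[C@@H]1CCC/C2=N\OC | intermediate
19 | 6α,19-diacetoxy-12-chloro-13,14,15,16,18-pentanor-neo-clerodan-4-one | ClCC[C@@]1(C)[C@H](C)C[C@H](OC(C)=O)[C@]2(COC(C)=O)[C@@H]1CCCC2=O | intermediate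
20 | 6α,19-diacetoxy-12-chloro-13,14,15,16,18-pentanor-neo-clerod-2-en-4-one | ClCC[C@@]1(C)[C@H](C)C[C@H](OC(C)=O)[C@]2(COC(C)=O)[C@@H]1CC=CC2=O | intermediate
21 | 6α,19-diacetoxy-12-chloro-4-(trimethylsilyloxy)-13,14,15,16,18-pentanor-neo-cleroda-1,3-diene (not isolated) | ClCC[C@@]1(C)[C@H](C)C[C@H](OC(C)=O)[C@]2(COC(C)=O)[C@@H]1C=CC=C2O[Si](C)(C)C | intermediate
22 | 6α,19-diacetoxy-12-chloro-1β,4β-epidioxy-4α-(trimethylsilyloxy)-13,14,15,16,18-pentanor-neo-clerod-2-ene (not isolated) | ClCC[C@@]1(C)[C@H](C)C[C@H](OC(C)=O)[C@]2(COC(C)=O)[C@@H]1[C@H]3C=C[C@]2(O[Si](C)(C)C)OO3 | intermediate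
23 | 6α,19-diacetoxy-12-chloro-1β-hydroxy-13,14,15,16,18-pentanor-neo-clerod-2-en-4-one | ClCC[C@@]1(C)[C@H](C)C[C@H](OC(C)=O)[C@]2(COC(C)=O)[C@@H]1[C@H](O)C=CC2=O | intermediate
24 | 6α,19-diacetoxy-12-chloro-1β-hydroxy-13,14,15,16,18-pentanor-neo-clerodan-4-one | ClCC[C@@]1(C)[C@H](C)C[C@H](OC(C)=O)[C@]2(COC(C)=O)[C@@H]1[C@H](O)CCC2=O | intermediate
25 | 6α,19-diacetoxy-12-chloro-13,14,15,16-tetranor-neo-clerod-4(18)-en-1β-ol | ClCC[C@@]1(C)[C@H](C)C[C@H](OC(C)=O)[C@]2(COC(C)=O)[C@@H]1[C@H](O)CCC2=C | intermediate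
26 | 6α,19-diacetoxy-12-iodo-13,14,15,16-tetranor-neo-clerod-4(18)-en-1β-ol (not isolated) | ICC[C@@]1(C)[C@H](C)C[C@H](OC(C)=O)[C@]2(COC(C)=O)[C@@H]1[C@H](O)CCC2=C | intermediate
27 | 6α,19-diacetoxy-1β-hydroxy-13,14,15,16-tetranor-neo-clerod-4(18)-en-12-al | O=CC[C@@]1(C)[C@H](C)C[C@H](OC(C)=O)[C@]2(COC(C)=O)[C@@H]1[C@H](O)CCC2=C | intermediate
28 | 4-bromofuran-2(5H)-one | BrC1=CC(=O)OC1 | starting material
29 | (12S)-6α,19-diacetoxy-1β,12-dihydroxy-neo-cleroda-4(18),13-dien-15,16-olide | O[C@@H](C[C@@]1(C)[C@H](C)C[C@H](OC(C)=O)[C@]2(COC(C)=O)[C@@H]1[C@H](O)CCC2=C)C1=CC(=O)OC1 | intermediate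
30 | (S)-2-methylbutanoic anhydride | CC[C@H](C)C(=O)OC(=O)[C@@H](C)CC | starting material
31 | (12S)-6α,19-diacetoxy-1β,12-bis[(2S)-2-methylbutanoyloxy]-neo-cleroda-4(18),13-dien-15,16-olide | CC[C@H](C)C(=O)O[C@@H](C[C@@]1(C)[C@H](C)C[C@H](OC(C)=O)[C@]2(COC(C)=O)[C@@H]1[C@H](OC(=O)[C@@H](C)CC)CCC2=C)C1=CC(=O)OC1 | intermediate
32 | ajugaciliatin A | CC[C@H](C)C(=O)O[C@@H](C[C@@]1(C)[C@H](C)C[C@H](OC(C)=O)[C@]2(COC(C)=O)[C@@H]1[C@H](OC(=O)[C@@H](C)CC)CC[C@]2(O)CCl)C1=CC(=O)OC1 | target

## Step count and weakest steps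

Total step count: 20. Longest linear sequence: 20 steps (1 → 32); 28 and 30 are bought.

The three steps most likely to fail are 4, 9 and 10.

Step 4 (one-pot cyclisation and five-fold shift). The danger is proton loss at the labdane stage before the shifts run. The fallback separates ring formation from the backbone rearrangement. It sets out from 5: cyclisation with Et2AlCl (CH2Cl2, −78 °C) gives the ordinary bicyclisation product, 12-chloro-18-(tert-butyldiphenylsilyloxy)-13,14,15,16-tetranor-ent-labd-7-en-3α-ol F1 (with its Δ8 isomers). F1 is then equilibrated with catalytic TfOH in HFIP at 0 °C. Protonation at C7 regenerates the C8 cation reversibly, and the same five shifts run under thermodynamic control into the only irreversible exit, the protonated C3 ketone 6. DBU then gives 7, where the fallback rejoins the route.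

Step 9 (C6–H acetoxylation). If cyclopalladation at the hindered peri methylene fails, the C–H bond is broken by a radical instead. The fallback sets out from 11: NH2OH·HCl/NaOAc gives the free oxime F2. TEMPO/K2CO3 in DMF at 130 °C generates the iminoxyl radical (E/Z oximes equilibrate), which abstracts the in-plane H6α by 1,5-hydrogen transfer; oxidation and ring closure give the fused isoxazoline F3. Mo(CO)6 in wet MeCN cleaves the N–O bond to the β-hydroxy imine F4, which hydrolyses in the same flask to the 6α-hydroxy ketone F5. MeONH2·HCl/pyridine converts F5 into 14, where the route is rejoined.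

Step 10 (C19–H silylation). If the silyl ether of the crowded 6α-alcohol next to the oxime ether will not close onto C19, the order of the two C–H oxidations is inverted and the directing group changed. The fallback sets out from 11: NaBH4 reduces the ketone from the β face to the equatorial 4α-alcohol F6. Et2SiH2/[Ir] gives the hydridosilyl ether F7, Ir/Me4phen/norbornene closes the oxasilolane F8 onto C19 (the only γ-methyl), and Tamao oxidation gives the 4α,19-diol F9. Ac2O (1.1 equiv, pyridine, 0 °C) acetylates only the primary alcohol to F10, Dess–Martin oxidation gives the keto acetate F11, and MeONH2·HCl gives the oxime ether F12. The Pd/PhI(OAc)2 acetoxylation of step 9, run without the methanolysis, then gives diacetate 18 directly, where the route is rejoined.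

## Further compounds

F1 | step 4 | 12-chloro-18-(tert-butyldiphenylsilyloxy)-13,14,15,16-tetranor-ent-labd-7-en-3α-ol | ClCC[C@@H]1C(C)=CC[C@H]2[C@@]1(C)CC[C@@H](O)[C@]2(C)CO[Si](c3ccccc3)(c3ccccc3)C(C)(C)C
F2 | step 9 | 12-chloro-13,14,15,16,18-pentanor-neo-clerodan-4-one oxime | ClCC[C@@]1(C)[C@H](C)CC[C@]2(C)[C@@H]1CCC/C2=N\O
F3 | step 9 | isoxazoline fused at C4–C5–C6 (O on C6α, N=C4) of the 12-chloro-pentanor-neo-clerodane | ClCC[C@@]1(C)[C@H](C)C[C@@H]3ON=C4CCC[C@H]1[C@@]34C
F4 | step 9 | 12-chloro-6α-hydroxy-13,14,15,16,18-pentanor-neo-clerodan-4-imine | ClCC[C@@]1(C)[C@H](C)C[C@H](O)[C@]2(C)[C@@H]1CCCC2=N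
F5 | step 9 | 12-chloro-6α-hydroxy-13,14,15,16,18-pentanor-neo-clerodan-4-one | ClCC[C@@]1(C)[C@H](C)C[C@H](O)[C@]2(C)[C@@H]1CCCC2=O
F6 | step 10 | 12-chloro-13,14,15,16,18-pentanor-neo-clerodan-4α-ol | ClCC[C@@]1(C)[C@H](C)CC[C@]2(C)[C@@H]1CCC[C@H]2O
F7 | step 10 | 4α-(diethylsilyloxy)-12-chloro-13,14,15,16,18-pentanor-neo-clerodane | ClCC[C@@]1(C)[C@H](C)CC[C@]2(C)[C@@H]1CCC[C@H]2O[SiH](CC)CC
F8 | step 10 | 4α-O,19-C-diethylsilanediyl oxasilolane of the 12-chloro-pentanor-neo-clerodane | ClCC[C@@]1(C)[C@H](C)CC[C@@]23C[Si](CC)(CC)O[C@@H]2CCC[C@@H]31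
F9 | step 10 | 12-chloro-13,14,15,16,18-pentanor-neo-clerodane-4α,19-diol | ClCC[C@@]1(C)[C@H](C)CC[C@]2(CO)[C@@H]1CCC[C@H]2O
F10 | step 10 | 19-acetoxy-12-chloro-13,14,15,16,18-pentanor-neo-clerodan-4α-ol | ClCC[C@@]1(C)[C@H](C)CC[C@]2(COC(C)=O)[C@@H]1CCC[C@H]2O
F11 | step 10 | 19-acetoxy-12-chloro-13,14,15,16,18-pentanor-neo-clerodan-4-one | ClCC[C@@]1(C)[C@H](C)CC[C@]2(COC(C)=O)[C@@H]1CCCC2=O
F12 | step 10 | 19-acetoxy-12-chloro-13,14,15,16,18-pentanor-neo-clerodan-4-one (E)-O-methyl oxime | ClCC[C@@]1(C)[C@H](C)CC[C@]2(COC(C)=O)[C@@H]1CCC/C2=N\OC
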